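## The problem

The target is an isoflavone: a 5,7-dihydroxylated benzene ring A fused to a γ-pyrone ring C, which carries at C3 a ring B with three contiguous substituents, 3'-OH, 4'-OMe and a 5'-(3-methylbut-2-enyl) group. It has no stereocentre, so the synthesis is a matter of regiochemistry and timing; the only stereochemical element on the way is the geometry of one enol-ether double bond in an open-chain intermediate. Ring B is the awkward half: the carbon substituent sits ortho to the methoxy group and meta to the free hydroxyl, the opposite of what a hydroxyl-directed electrophilic substitution of an isovanillin-type ring gives, and the two neighbouring oxygens must end up differently substituted. The prenyl group is the fragile one: its trisubstituted alkene adds acids and is reduced by catalytic hydrogenation, so it should arrive late and the phenol protecting groups must come off without hydrogen and without hot acid. The γ-pyrone is opened at C2 by hard nucleophiles and hot alkali. The three phenols must be masked while C4 is made electrophilic. The feature that opens the key step is that C4 is an aryl ketone bound to C4a of ring A, and ring A is a symmetric 1,3,5-trioxygenated benzene: once O1 is tied to C2, the two ring carbons ortho to O1 are equivalent, each is activated by all three oxygens, and they are the only positions an acyl group at C4 can reach, so ring C can be closed at carbon with no regiochemical choice.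

## Retrosynthesis

**Benzyl ethers and the prenyl bond (15 ⇒ 14 ⇒ 13).** The three O–benzyl bonds of 14 are cut last and, before them, the bond between C5' and the prenyl CH2, which leads back to aryl bromide 13. Introducing the prenyl group after ring closure is preferred to carrying it through, because step 10 releases a strong acid that would add to the alkene. Benzyl is preferred to methyl, which could not be told from the 4'-methoxy group, and to acetal-type ethers, which would not survive step 10. Compound 13 is simpler by five carbons and holds only groups that tolerate acid, base and heat. The forward steps must transfer the allylic group through its primary carbon and remove benzyl without hydrogen or hot acid.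

**Ring C at C4–C4a (13 ⇒ 11, through 12).** The bond between the carbonyl carbon C4 and C4a is cut, opening ring C to the Z aryloxyacrylic acid 11, which cyclises through its mixed anhydride 12. Cutting O1–C2 or C2–C3 instead leads to a deoxybenzoin, whose assembly needs an intermolecular acylation of ring A in which a doubly benzylated phenol offers two different activated carbons. Here the tether allows only the two equivalent ortho positions. Cutting C3–C1' would call for a ring B boron reagent that also carries the bromine. Compound 11 has one ring fewer. The forward step needs a mild acyl activation that spares benzyl ethers, and the aryloxy group cis to the carboxyl.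

**Enol ether at O1–C2 (11 ⇒ 10 ⇒ 8 + 9).** Behind acid 11 stands ester 10, and in 10 the bond between the ring A oxygen and the future C2 is cut, giving the purchased phenol 9 and the Z enol tosylate 8. The cut divides the molecule into halves of similar size. The joining reaction runs under base, which matters: an acid-catalysed condensation of 9 with a formyl ester would send the electron-rich ring carbon onto the electrophile and end in a 3-arylcoumarin. The forward steps need attack through oxygen at carbon rather than at sulfur, retention of the double-bond geometry, and a saponification that does not expel the aryloxide.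

**Formyl carbon (8 ⇒ 7 ⇒ 6).** The O–S bond of 8 is cut and then the bond between the future C2 and C3 of 7, leading to arylacetic ester 6 and a one-carbon formate electrophile. This is preferred to an aminomethylenation because the free enol 7 can be sulfonylated under chelation control, which fixes the Z geometry that 11 needs. Compound 6 is a plain arylacetate. The forward steps are a crossed Claisen condensation and a Z-selective sulfonylation.

**One-carbon homologation (6 ⇒ 5 ⇒ 4).** The bond between the future C3 and C4 is cut: the aldehyde carbon of 4 becomes the benzylic CH2 and the added carbon becomes C4. Two steps through the ketene dithioacetal S-oxide 5 are preferred to the four of a reduction, halogenation, cyanide displacement and alcoholysis sequence. The forward steps must tolerate the aryl bromide and the benzyl ether.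

**Oxygen pattern of ring B (4 ⇒ 3 ⇒ 2 ⇒ 1).** The benzyl and methyl O–C bonds are cut, back to catechol 2 and to purchased 5-bromovanillin 1. The bromine must stand ortho to the oxygen that ends as OMe and meta to the one that ends as OH. Electrophilic bromination reaches that position only under direction of a free 4-hydroxyl, as in 1, so the methyl group has to move from O3 to O4. The forward steps are a demethylation and a monomethylation that relies on the higher acidity of the hydroxyl para to the aldehyde.

## Roads not taken

**Alternative 1:** The cut is made inside ring A, at C4a–C5. Ring A would be folded from the open-chain triketo ester methyl 8-[4-methoxy-3-(methoxymethoxy)-5-(3-methylbut-2-enyl)phenyl]-3,5,7-trioxooctanoate A1. Under KOH in MeOH or Mg(OMe)2 its C6 methylene attacks the ester carbon to give the deoxybenzoin 2-[4-methoxy-3-(methoxymethoxy)-5-(3-methylbut-2-enyl)phenyl]-1-(2,4,6-trihydroxyphenyl)ethanone A2.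

- Merits: the Claisen mode delivers ring A with all three oxygens in place and no regiochemical question. The medium is basic, so the prenyl group and an acetal protecting group can be carried from the start. A1 could in principle come in one step from a ring B arylacetic ester and the polyanion of a diketo ester. No late cross-coupling and no Lewis-acid deprotection would be needed, and in those two respects it is better than the chosen plan.
- Weak points: a tetracarbonyl chain is a mixture of tautomers. Its C2 methylene can attack the C7 ketone in the aldol mode and give a resorcylic ester instead. The C8 protons between ketone and aryl are the most acidic and invite the wrong enolate. Acylation of a polyanion by an enolisable arylacetic ester is prone to simple proton transfer.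
- A2 is not yet an isoflavone: C2 must still be inserted and ring C closed on a free triphenol. A ketone of the type of A2 is also available in one step by Hoesch acylation of the commercial symmetric triphenol, so the fold builds a ring that can be bought.
- Comparison: against the shorter paper count, the chosen plan sets a ring A taken intact from 9, a ring closure that finishes the isoflavone skeleton, and known reaction types at every stage.

**Alternative 2:** Two bonds of ring C, O1–C8a and C4–C4a, are cut at once. CsF would release the aryne from 3,5-bis(methoxymethoxy)-2-(trimethylsilyl)phenyl trifluoromethanesulfonate A3. The enolate oxygen of methyl (Z)-3-hydroxy-2-[4-methoxy-3-(methoxymethoxy)-5-(3-methylbut-2-enyl)phenyl]prop-2-enoate A4 adds to it, and the aryl anion so formed attacks the ester, giving 5,7-bis(methoxymethoxy)-3-[4-methoxy-3-(methoxymethoxy)-5-(3-methylbut-2-enyl)phenyl]chromen-4-one A5.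

- Merits: this is the most convergent of the four plans. A4 is the prenylated analogue of 7, so steps 7 to 11 of the chosen route would be replaced by one operation. The prenyl group would be present from the start, and the acetal groups of A5 come off with dilute acid, a gentler ending than step 12. The regiochemistry is favourable: a nucleophile adds to a 3-alkoxyaryne at the carbon remote from the alkoxy group and leaves the anion next to it, where C4a lies.
- Weak points: enolates of 1,3-dicarbonyl compounds usually attack arynes through carbon and go on to C-arylation or insertion into the C–C bond. The oxygen-first pathway is established for salicylates but not for open-chain formyl ester enolates. The aryl anion may also simply be protonated. A3 needs several steps of its own, whereas 9 is purchased.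
- Comparison: Alternative 2 is better in step economy and in the mildness of its last step if its key step works. The chosen plan sets against it that each bond formation belongs to a known reaction type on this class of substrate.

**Alternative 3:** Ring C is cut at O1–C2, with C2 present as the terminal methylene of the α-aryl enone 2-[3-bromo-4-methoxy-5-(methoxymethoxy)phenyl]-1-[2-hydroxy-4,6-bis(methoxymethoxy)phenyl]prop-2-en-1-one A6. Catalytic I2 in hot DMSO would add the C8a hydroxyl to that methylene, giving the isoflavanone 3-[3-bromo-4-methoxy-5-(methoxymethoxy)phenyl]-5,7-bis(methoxymethoxy)chroman-4-one A7. The same flask would dehydrogenate it across C2–C3 to 3-[3-bromo-4-methoxy-5-(methoxymethoxy)phenyl]-5,7-bis(methoxymethoxy)chromen-4-one A8.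

- Merits: the plan stands on the deoxybenzoin, the most travelled intermediate of isoflavone chemistry. It comes from one acylation of a symmetric triphenol, so no regiochemical question arises. The hydrogen-bonded ortho hydroxyl stays free by itself when the others are protected. The oxa-Michael closure is a favoured 6-endo-trig process onto an unhindered CH2. In step count to the brominated isoflavone it is probably shorter than the chosen plan, and in precedent for the ring A acylation at least as good. Both plans share the late prenylation.
- Weak points: C2 enters at the methylene oxidation level and must then be oxidised. The HI formed from I2 in hot DMSO threatens the acetal ethers. The free positions C6 and C8 of the trioxygenated ring A are prone to iodination. A6 is a reactive enone that may cyclise or oligomerise before it is wanted.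
- Comparison: against the shorter count, the chosen plan sets a closure that needs no oxidant and no halogen, introduces C2 at the right oxidation level, and uses benzyl ethers that are stable under the closing conditions.

Key step: step 10

Remark: 7 is a tautomeric mixture and is written as its hydrogen-bonded Z enol; 5 is racemic at sulfur and is drawn as the E alkene, and neither point bears on the outcome because both sp2 carbons of 5 are converted in step 5.

## Route

Step 1
Reactants: 1 5-bromovanillin (3-bromo-4-hydroxy-5-methoxybenzaldehyde)
Product: 2 3-bromo-4,5-dihydroxybenzaldehyde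
Conditions: AlCl3, pyridine, CH2Cl2, reflux; then aq. HCl
Reagents that add atoms: none
Why: Chelation-assisted O-demethylation of a guaiacol: AlCl3 binds the phenoxide oxygen and the neighbouring methoxy oxygen, and pyridine takes the methyl group by SN2 attack; the aldehyde and the aryl bromide are inert to these conditions.

Step 2
Reactants: 2 3-bromo-4,5-dihydroxybenzaldehyde
Product: 3 3-bromo-5-hydroxy-4-methoxybenzaldehyde
Conditions: MeI (1.05 equiv), Li2CO3, DMF, 40 °C
Reagents that add atoms: iodomethane, CI
Why: Regioselective Williamson etherification under acidity control: the hydroxyl para to the formyl group and ortho to bromine is much the more acidic, so the weak base Li2CO3 should form only that phenoxide and one equivalent of MeI should methylate it alone.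

Step 3
Reactants: 3 3-bromo-5-hydroxy-4-methoxybenzaldehyde
Product: 4 3-(benzyloxy)-5-bromo-4-methoxybenzaldehyde
Conditions: BnBr, K2CO3, DMF, rt
Reagents that add atoms: benzyl bromide, BrCc1ccccc1
Why: Williamson etherification of the one remaining phenol; benzyl is chosen because it survives base, methanolic HCl and trifluoroacetic anhydride and can later be removed by BCl3 without hydrogen.

Step 4
Reactants: 4 3-(benzyloxy)-5-bromo-4-methoxybenzaldehyde
Product: 5 1-(benzyloxy)-3-bromo-2-methoxy-5-[(E)-2-(methylsulfanyl)-2-(methylsulfinyl)ethenyl]benzene (racemic at sulfur)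
Conditions: MeS(O)CH2SMe, Triton B (cat.), THF, reflux
Reagents that add atoms: methyl (methylsulfinyl)methyl sulfide, CSCS(C)=O
Why: Knoevenagel-type condensation, the first stage of the Ogura–Tsuchihashi arylacetic ester synthesis: the carbanion stabilised by both sulfur groups adds to the unhindered aldehyde and water is lost, giving the ketene dithioacetal S-oxide whose new carbon will become C4.

Step 5
Reactants: 5 1-(benzyloxy)-3-bromo-2-methoxy-5-[(E)-2-(methylsulfanyl)-2-(methylsulfinyl)ethenyl]benzene
Product: 6 methyl 2-[3-(benzyloxy)-5-bromo-4-methoxyphenyl]acetate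
Conditions: HCl, MeOH, rt → 50 °C
Reagents that add atoms: methanol, CO
Why: Second stage of the Ogura–Tsuchihashi synthesis: protonation at the benzylic carbon, addition of methanol to the sulfur-stabilised cation and Pummerer-type loss of the two sulfur groups as dimethyl disulfide should give the arylacetic ester; the aryl benzyl ether and the bromide tolerate methanolic HCl at this temperature.

Step 6
Reactants: 6 methyl 2-[3-(benzyloxy)-5-bromo-4-methoxyphenyl]acetate
Product: 7 methyl (Z)-2-[3-(benzyloxy)-5-bromo-4-methoxyphenyl]-3-hydroxyprop-2-enoate
Conditions: HCO2Me, NaH, THF, 0 °C → rt; then aq. HCl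
Reagents that add atoms: methyl formate, COC=O
Why: Crossed Claisen condensation with a non-enolisable formate; the doubly stabilised enolate of the product drives the equilibrium, and acidification should give the α-formyl ester as its hydrogen-bonded Z enol, the added carbon being the future C2.

Step 7
Reactants: 7 methyl (Z)-2-[3-(benzyloxy)-5-bromo-4-methoxyphenyl]-3-hydroxyprop-2-enoate
Product: 8 methyl (Z)-2-[3-(benzyloxy)-5-bromo-4-methoxyphenyl]-3-{[(4-methylphenyl)sulfonyl]oxy}prop-2-enoate
Conditions: TsCl, TMEDA, LiCl, MeCN, 0 °C
Reagents that add atoms: p-toluenesulfonyl chloride, Cc1ccc(cc1)S(Cl)(=O)=O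
Why: Chelation-controlled enol sulfonylation: Li+ bridges the enolate and ester oxygens, so the enol oxygen is sulfonylated while cis to the ester and the Z enol tosylate should result, as in the Z-selective tosylation of β-keto esters and α-formyl esters under these conditions.

Step 8
Reactants: 8 methyl (Z)-2-[3-(benzyloxy)-5-bromo-4-methoxyphenyl]-3-{[(4-methylphenyl)sulfonyl]oxy}prop-2-enoate; 9 3,5-bis(benzyloxy)phenol
Product: 10 methyl (Z)-3-[3,5-bis(benzyloxy)phenoxy]-2-[3-(benzyloxy)-5-bromo-4-methoxyphenyl]prop-2-enoate
Conditions: Cs2CO3, MeCN, 0 °C → rt
Reagents that add atoms: none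
Why: Nucleophilic vinylic substitution by addition–elimination: the phenoxide adds through oxygen to the β-carbon of the acrylate and the stabilised carbanion expels tosylate after the shorter 60° rotation, the usual course for a good leaving group on a singly activated alkene, so the geometry is retained and the aryloxy group should end cis to the ester. The product is a deactivated push–pull alkene and should not re-add phenoxide when one equivalent of 9 is used.

Step 9
Reactants: 10 methyl (Z)-3-[3,5-bis(benzyloxy)phenoxy]-2-[3-(benzyloxy)-5-bromo-4-methoxyphenyl]prop-2-enoate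
Product: 11 (Z)-3-[3,5-bis(benzyloxy)phenoxy]-2-[3-(benzyloxy)-5-bromo-4-methoxyphenyl]prop-2-enoic acid
Conditions: LiOH, THF–H2O, rt; then aq. HCl, 0 °C
Reagents that add atoms: LiOH (lithium hydroxide), [Li+].[OH-]
Why: Saponification: hydroxide attacks the ester carbonyl, and the carboxylate formed shuts down conjugate addition at the β-carbon, as in the routine hydrolysis of 3-aryloxyacrylic and aryloxyfumaric esters; methanol is left out of the solvent so that no alkoxide can exchange with the aryloxy group.

Step 10
Reactants: 11 (Z)-3-[3,5-bis(benzyloxy)phenoxy]-2-[3-(benzyloxy)-5-bromo-4-methoxyphenyl]prop-2-enoic acid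
Product: 13 5,7-bis(benzyloxy)-3-[3-(benzyloxy)-5-bromo-4-methoxyphenyl]chromen-4-one, via mixed trifluoroacetic anhydride 12 (not isolated)
Conditions: (CF3CO)2O (1.5 equiv), CH2Cl2, 0 °C → rt
Reagents that add atoms: none
Why: Trifluoroacetic anhydride converts acid 11 into the mixed anhydride 12, which ionises to a β-aryloxy acylium ion (or reacts directly, with the trifluoroacetic acid released as catalyst); the ring A carbon ortho to the ether oxygen, also ortho and para to the two benzyloxy groups, attacks it, and loss of a proton from the arenium ion restores ring A and gives the C4 ketone. This is an intramolecular Friedel–Crafts acylation, the closest known reaction types being the acid-mediated cyclisation of 3-aryloxyacrylic acids to chromones and the acylation of polyalkoxyarenes by carboxylic acids activated with (CF3CO)2O. Ring C closes as a six-membered ring in a 6-exo-trig sense at the acyl carbon (the carbonyl oxygen stays outside the new ring), C4–C4a being the only skeletal bond formed. No stereocentre is created. The step needs ortho regioselectivity, which the substrate secures twice over: the two ortho carbons are equivalent by symmetry, and the para carbon cannot reach the acyl group through the short tether. It needs the aryloxy and acyl groups cis, which steps 7 and 8 set; any E isomer that has leaked through can still be drained, because donation from the aryloxy oxygen gives the C2–C3 bond of the acylium ion single-bond character and allows rotation to the reactive form. It needs acylation to outrun benzyl ether cleavage, which the absence of a strong Lewis or mineral acid and the low temperature should secure; ring B cannot compete because attack from it would close a four-membered ring. The bromine stands in for the acid-sensitive prenyl group during this step.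

Step 11
Reactants: 13 5,7-bis(benzyloxy)-3-[3-(benzyloxy)-5-bromo-4-methoxyphenyl]chromen-4-one
Product: 14 5,7-bis(benzyloxy)-3-[3-(benzyloxy)-4-methoxy-5-(3-methylbut-2-enyl)phenyl]chromen-4-one
Conditions: Bu3SnCH2CH=CMe2, Pd(PPh3)4, DMF, 100 °C
Reagents that add atoms: tributyl(3-methylbut-2-enyl)stannane, CCCC[Sn](CCCC)(CCCC)CC=C(C)C
Why: Stille coupling: oxidative addition of the aryl bromide to zerovalent palladium, transfer of the allylic group from tin and reductive elimination from the less hindered σ-allyl complex should place the primary carbon on C5'; the chromone, the benzyl ethers and the methyl ether are inert under these neutral conditions.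

Step 12
Reactants: 14 5,7-bis(benzyloxy)-3-[3-(benzyloxy)-4-methoxy-5-(3-methylbut-2-enyl)phenyl]chromen-4-one
Product: 15 5,7-dihydroxy-3-[3-hydroxy-4-methoxy-5-(3-methylbut-2-enyl)phenyl]chromen-4-one (CNP0231521.0)
Conditions: BCl3, C6HMe5, CH2Cl2, −78 °C; then MeOH, −78 °C → rt
Reagents that add atoms: none
Why: Lewis-acid debenzylation with a cation scavenger: BCl3 coordinates each benzyl ether oxygen (the 5-ether helped by the C4 carbonyl), the benzyl cation is trapped by pentamethylbenzene in a Friedel–Crafts alkylation before it can reach the prenyl alkene, and at −78 °C the methyl ether and the trisubstituted double bond should be left alone.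

## Compound list

1 | 5-bromovanillin (3-bromo-4-hydroxy-5-methoxybenzaldehyde) | COc1cc(C=O)cc(Br)c1O | starting material
2 | 3-bromo-4,5-dihydroxybenzaldehyde | O=Cc1cc(O)c(O)c(Br)c1 | intermediate
3 | 3-bromo-5-hydroxy-4-methoxybenzaldehyde | COc1c(O)cc(C=O)cc1Br | intermediate
4 | 3-(benzyloxy)-5-bromo-4-methoxybenzaldehyde | COc1c(OCc2ccccc2)cc(C=O)cc1Br | intermediate
5 | 1-(benzyloxy)-3-bromo-2-methoxy-5-[(E)-2-(methylsulfanyl)-2-(methylsulfinyl)ethenyl]benzene (racemic at sulfur) | CS(=O)/C(SC)=C/c1cc(Br)c(OC)c(OCc2ccccc2)c1 | intermediate
6 | methyl 2-[3-(benzyloxy)-5-bromo-4-methoxyphenyl]acetate | COC(=O)Cc1cc(Br)c(OC)c(OCc2ccccc2)c1 | intermediate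
7 | methyl (Z)-2-[3-(benzyloxy)-5-bromo-4-methoxyphenyl]-3-hydroxyprop-2-enoate | COC(=O)/C(=C\O)c1cc(Br)c(OC)c(OCc2ccccc2)c1 | intermediate
8 | methyl (Z)-2-[3-(benzyloxy)-5-bromo-4-methoxyphenyl]-3-{[(4-methylphenyl)sulfonyl]oxy}prop-2-enoate | COC(=O)/C(=C\OS(=O)(=O)c1ccc(C)cc1)c1cc(Br)c(OC)c(OCc2ccccc2)c1 | intermediate
9 | 3,5-bis(benzyloxy)phenol | Oc1cc(OCc2ccccc2)cc(OCc2ccccc2)c1 | starting material
10 | methyl (Z)-3-[3,5-bis(benzyloxy)phenoxy]-2-[3-(benzyloxy)-5-bromo-4-methoxyphenyl]prop-2-enoate | COC(=O)/C(=C\Oc1cc(OCc2ccccc2)cc(OCc2ccccc2)c1)c1cc(Br)c(OC)c(OCc2ccccc2)c1 | intermediate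
11 | (Z)-3-[3,5-bis(benzyloxy)phenoxy]-2-[3-(benzyloxy)-5-bromo-4-methoxyphenyl]prop-2-enoic acid | OC(=O)/C(=C\Oc1cc(OCc2ccccc2)cc(OCc2ccccc2)c1)c1cc(Br)c(OC)c(OCc2ccccc2)c1 | intermediate
12 | (Z)-3-[3,5-bis(benzyloxy)phenoxy]-2-[3-(benzyloxy)-5-bromo-4-methoxyphenyl]prop-2-enoic trifluoroacetic anhydride | O=C(OC(=O)C(F)(F)F)/C(=C\Oc1cc(OCc2ccccc2)cc(OCc2ccccc2)c1)c1cc(Br)c(OC)c(OCc2ccccc2)c1 | intermediate
13 | 5,7-bis(benzyloxy)-3-[3-(benzyloxy)-5-bromo-4-methoxyphenyl]chromen-4-one | O=c1c(-c2cc(Br)c(OC)c(OCc3ccccc3)c2)coc2cc(OCc3ccccc3)cc(OCc3ccccc3)c12 | intermediate
14 | 5,7-bis(benzyloxy)-3-[3-(benzyloxy)-4-methoxy-5-(3-methylbut-2-enyl)phenyl]chromen-4-one | O=c1c(-c2cc(CC=C(C)C)c(OC)c(OCc3ccccc3)c2)coc2cc(OCc3ccccc3)cc(OCc3ccccc3)c12 | intermediate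
15 | 5,7-dihydroxy-3-[3-hydroxy-4-methoxy-5-(3-methylbut-2-enyl)phenyl]chromen-4-one | COc1c(O)cc(-c2coc3cc(O)cc(O)c3c2=O)cc1CC=C(C)C | target

## Step count and least certain steps

Total step count: 12. Longest linear sequence: 12 steps (1 to 15); 9 enters as a purchased compound at step 8.

**Step 10 (key step).** The most likely failure is upstream erosion of the cis geometry in steps 8 and 9, so that ring closure has to wait for an isomerisation that the mild medium may not provide. The very electron-rich ring A may also be trifluoroacetylated or acylated intermolecularly, and benzyl ethers may be cleaved if the medium has to be made more acidic. The fallback leaves the aryloxyacrylate and forms C4–C4a intermolecularly on a symmetric ring A. It sets out from aldehyde 4. Van Leusen reductive cyanation (TosMIC, t-BuOK, DME, −40 °C; then MeOH, reflux) should give 2-[3-(benzyloxy)-5-bromo-4-methoxyphenyl]acetonitrile F1. Hoesch acylation of commercial phloroglucinol (benzene-1,3,5-triol) with F1 (ZnCl2, HCl, Et2O, 0 °C; then hot water) should give 2-[3-(benzyloxy)-5-bromo-4-methoxyphenyl]-1-(2,4,6-trihydroxyphenyl)ethanone F2, with no regiochemical question because the triol is symmetric. One-carbon insertion and ring closure with BF3·OEt2, DMF and MeSO2Cl should give 3-[3-(benzyloxy)-5-bromo-4-methoxyphenyl]-5,7-dihydroxychromen-4-one F3. Benzylation of both phenols (BnBr, K2CO3, DMF, 60 °C) comes back to the route at 13.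

**Step 8.** The phenoxide may attack the sulfonyl sulfur instead of the β-carbon, which transfers the tosyl group and returns the enolate of 7. Reversible re-addition of phenoxide may also scramble the double-bond geometry. The fallback replaces the sulfonate by an amine leaving group and accepts thermodynamic control. It sets out from ester 6. Condensation with Me2NCH(OMe)2 (toluene, 100 °C) should give methyl (E)-2-[3-(benzyloxy)-5-bromo-4-methoxyphenyl]-3-(dimethylamino)prop-2-enoate F4. Amine–phenol exchange with 9 (CF3CO2H, 1 equiv, toluene, rt → 60 °C) should give methyl (E)-3-[3,5-bis(benzyloxy)phenoxy]-2-[3-(benzyloxy)-5-bromo-4-methoxyphenyl]prop-2-enoate F5. Saponification (LiOH, THF–H2O) should give (E)-3-[3,5-bis(benzyloxy)phenoxy]-2-[3-(benzyloxy)-5-bromo-4-methoxyphenyl]prop-2-enoic acid F6. Cyclisation with (CF3CO)2O in CF3CO2H–CH2Cl2, where the E to Z exchange takes place in the flask before ring closure, comes back to the route at 13.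

**Step 11.** The allylic group may be transferred through its tertiary terminus, giving the 1,1-dimethylallyl isomer. Oxidative addition at the hindered, electron-rich bromide next to the methoxy group may be slow enough for protodebromination to compete. The fallback builds the prenyl group in two stages from a symmetric allyl group. It sets out from 13. Stille allylation (Bu3SnCH2CH=CH2, Pd(PPh3)4, DMF, 100 °C) should give 5,7-bis(benzyloxy)-3-[3-(benzyloxy)-4-methoxy-5-(prop-2-enyl)phenyl]chromen-4-one F7. Olefin cross-metathesis with 2-methylbut-2-ene and the second-generation Grubbs catalyst, (H2IMes)(PCy3)Cl2Ru=CHPh, in CH2Cl2 at 40 °C comes back to the route at 14.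

**Step 12.** Hydrogen chloride or a benzyl cation may add to the prenyl double bond. The 7-O-benzyl group may be removed incompletely at −78 °C, and warming to complete it risks chelation-assisted loss of the methyl ether next to the freed 3'-oxygen. The fallback removes the benzyl groups before the alkene exists and relays the phenols through acetates. It sets out from 13. BCl3 and C6HMe5 (CH2Cl2, −78 → 0 °C) should give 3-(3-bromo-5-hydroxy-4-methoxyphenyl)-5,7-dihydroxychromen-4-one F8. Acetylation (Ac2O, pyridine) should give 3-[3-(acetyloxy)-5-bromo-4-methoxyphenyl]-4-oxo-4H-chromene-5,7-diyl diacetate F9. Stille prenylation as in step 11 should give 3-[3-(acetyloxy)-4-methoxy-5-(3-methylbut-2-enyl)phenyl]-4-oxo-4H-chromene-5,7-diyl diacetate F10. Mild methanolysis (K2CO3 cat., MeOH, 0 °C) comes back to the route at 15.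

## Further compounds

F1 | step 10 | 2-[3-(benzyloxy)-5-bromo-4-methoxyphenyl]acetonitrile | N#CCc1cc(Br)c(OC)c(OCc2ccccc2)c1
F2 | step 10 | 2-[3-(benzyloxy)-5-bromo-4-methoxyphenyl]-1-(2,4,6-trihydroxyphenyl)ethanone | O=C(Cc1cc(Br)c(OC)c(OCc2ccccc2)c1)c1c(O)cc(O)cc1O
F3 | step 10 | 3-[3-(benzyloxy)-5-bromo-4-methoxyphenyl]-5,7-dihydroxychromen-4-one | O=c1c(-c2cc(Br)c(OC)c(OCc3ccccc3)c2)coc2cc(O)cc(O)c12
F4 | step 8 | methyl (E)-2-[3-(benzyloxy)-5-bromo-4-methoxyphenyl]-3-(dimethylamino)prop-2-enoate | COC(=O)/C(=C/N(C)C)c1cc(Br)c(OC)c(OCc2ccccc2)c1
F5 | step 8 | methyl (E)-3-[3,5-bis(benzyloxy)phenoxy]-2-[3-(benzyloxy)-5-bromo-4-methoxyphenyl]prop-2-enoate | COC(=O)/C(=C/Oc1cc(OCc2ccccc2)cc(OCc2ccccc2)c1)c1cc(Br)c(OC)c(OCc2ccccc2)c1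
F6 | step 8 | (E)-3-[3,5-bis(benzyloxy)phenoxy]-2-[3-(benzyloxy)-5-bromo-4-methoxyphenyl]prop-2-enoic acid | OC(=O)/C(=C/Oc1cc(OCc2ccccc2)cc(OCc2ccccc2)c1)c1cc(Br)c(OC)c(OCc2ccccc2)c1
F7 | step 11 | 5,7-bis(benzyloxy)-3-[3-(benzyloxy)-4-methoxy-5-(prop-2-enyl)phenyl]chromen-4-one | O=c1c(-c2cc(CC=C)c(OC)c(OCc3ccccc3)c2)coc2cc(OCc3ccccc3)cc(OCc3ccccc3)c12
F8 | step 12 | 3-(3-bromo-5-hydroxy-4-methoxyphenyl)-5,7-dihydroxychromen-4-one | COc1c(O)cc(-c2coc3cc(O)cc(O)c3c2=O)cc1Br
F9 | step 12 | 3-[3-(acetyloxy)-5-bromo-4-methoxyphenyl]-4-oxo-4H-chromene-5,7-diyl diacetate | COc1c(OC(C)=O)cc(-c2coc3cc(OC(C)=O)cc(OC(C)=O)c3c2=O)cc1Br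
F10 | step 12 | 3-[3-(acetyloxy)-4-methoxy-5-(3-methylbut-2-enyl)phenyl]-4-oxo-4H-chromene-5,7-diyl diacetate | COc1c(OC(C)=O)cc(-c2coc3cc(OC(C)=O)cc(OC(C)=O)c3c2=O)cc1CC=C(C)C
A1 | alternative 1 | methyl 8-[4-methoxy-3-(methoxymethoxy)-5-(3-methylbut-2-enyl)phenyl]-3,5,7-trioxooctanoate | COC(=O)CC(=O)CC(=O)CC(=O)Cc1cc(OCOC)c(OC)c(CC=C(C)C)c1
A2 | alternative 1 | 2-[4-methoxy-3-(methoxymethoxy)-5-(3-methylbut-2-enyl)phenyl]-1-(2,4,6-trihydroxyphenyl)ethanone | O=C(Cc1cc(OCOC)c(OC)c(CC=C(C)C)c1)c1c(O)cc(O)cc1O
A3 | alternative 2 | 3,5-bis(methoxymethoxy)-2-(trimethylsilyl)phenyl trifluoromethanesulfonate | COCOc1cc(OCOC)c([Si](C)(C)C)c(OS(=O)(=O)C(F)(F)F)c1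
A4 | alternative 2 | methyl (Z)-3-hydroxy-2-[4-methoxy-3-(methoxymethoxy)-5-(3-methylbut-2-enyl)phenyl]prop-2-enoate | COC(=O)/C(=C\O)c1cc(OCOC)c(OC)c(CC=C(C)C)c1
A5 | alternative 2 | 5,7-bis(methoxymethoxy)-3-[4-methoxy-3-(methoxymethoxy)-5-(3-methylbut-2-enyl)phenyl]chromen-4-one | COCOc1cc(OCOC)c2c(c1)occ(-c1cc(OCOC)c(OC)c(CC=C(C)C)c1)c2=O
A6 | alternative 3 | 2-[3-bromo-4-methoxy-5-(methoxymethoxy)phenyl]-1-[2-hydroxy-4,6-bis(methoxymethoxy)phenyl]prop-2-en-1-one | C=C(C(=O)c1c(O)cc(OCOC)cc1OCOC)c1cc(Br)c(OC)c(OCOC)c1
A7 | alternative 3 | 3-[3-bromo-4-methoxy-5-(methoxymethoxy)phenyl]-5,7-bis(methoxymethoxy)chroman-4-one (racemic) | COCOc1cc(OCOC)c2c(c1)OCC(c1cc(Br)c(OC)c(OCOC)c1)C2=O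
A8 | alternative 3 | 3-[3-bromo-4-methoxy-5-(methoxymethoxy)phenyl]-5,7-bis(methoxymethoxy)chromen-4-one | COCOc1cc(OCOC)c2c(c1)occ(-c1cc(Br)c(OC)c(OCOC)c1)c2=O
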